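TBS = tert-butyldimethylsilyl throughout. Atom labels C1–C8 (ring A) and C1′–C8′ (ring B) follow the target: C1 quaternary, C2 carbinol, C3 ring alkene carbon, C7 exocyclic CH, C8 central CH2.

## Structural features

The target has two cyclohexane rings, ring A and ring B, which are not fused but tied together by a four-carbon chain. Each ring carbon C3 (C3′) is one end of an exocyclic trisubstituted alkene, and the alkene CH carbons C7 and C7′ are linked through C8–C8′, so the centre of the molecule is a 1,5-diene. Both alkenes are Z, with C8 (C8′) on the side of the carbinol carbon C2 (C2′). In each ring the secondary allylic carbinol C2 sits next to the quaternary carbon C1, which carries a methyl group and a 4-methylpent-3-enoyl chain. Ring A is (1R,2R) with hydroxyl cis to methyl and ring B is (1′S,2′R) with hydroxyl trans to methyl, so the halves are diastereomers and no homodimerisation can be used. The fragile groups are the β,γ-unsaturated ketones (conjugation with acid or base), the β-hydroxy ketones on a non-enolisable carbon (retro-aldol), the Z-allylic carbinols (ionisation, Z/E drift, closure to a 2,5-dihydrofuran once C8 bears a leaving group) and four trisubstituted alkenes that are ene substrates for singlet oxygen. The real difficulty is to combine, twice and with opposite relative configuration, a quaternary stereocentre, its neighbouring carbinol and a Z exocyclic alkene, and then to join two allylic sp3 carbons without losing alkene geometry. The key step exploits the unit C2(–O)–C3=C7–C8: once C8 bears oxygen it is a Z-2-ene-1,4-diol, the reduced form of the six-membered endoperoxide that dioxygen forms with the semicyclic diene C2=C3–C7=C8 of a 1-vinylcyclohexene.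

## Logic of the disconnections

41 to 40. The two O–Si bonds at C2 and C2′ are cut last. The ring carbinols must stay masked while the side-chain carbinols are oxidised, and a silyl ether is the one mask that comes off without base. The forward step must be a non-basic fluoride cleavage that leaves the β,γ-enones and β-hydroxy ketones alone.

40 to 35, through 39 and 37, with 36 and 38. Each side chain is cut twice: at the bond between the carbonyl carbon and its CH2 (formyl carbon of 35 plus the allyl group of 36) and at the terminal C=CMe2 bond (metathesis with 38). A prenyl metal would attack a neopentyl aldehyde through its γ-carbon, whereas allyl cannot give a regioisomer. Both chains are treated at once, so two equivalents of 36 and of 38 are consumed. The forward steps need a metathesis that touches only monosubstituted alkenes and an oxidation that is neither acidic nor basic.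

35 to 33, through 34. The two formyl groups go back to CH2O–Si. This is only a change of oxidation state, but it demands that the primary silyl ethers of 33 be cleaved beside the secondary ones.

33 to 30 and 19, through 32. The bond C8–C8′ is cut. It is the only cut that gives two halves of equal size that both come from one kind of precursor. Forward, 30 supplies C8′ as its carbanion 31 and 19 supplies C8 as an allylic electrophile; the sulfonyl group of 32 is then removed. The demands are SN2 rather than SN2′ attack, no 1,4-elimination from the carbanion, retention of both Z alkenes, and hydride delivery to C8′ in the desulfonylation.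

30 to 25, through 29, 28, 27 and 26. In ring B the C2′–H bond of 28 is cut back to 27, which comes from 26 of opposite C2′ configuration; C8′–S goes back to C8′–O. The cycloaddition puts oxygen on the face ring B does not want, so C2′ is erased and reset. The hydride must add anti to CH2OTBS and the Z-enone must not isomerise.

19 to 16, through 18. C8–Cl goes back to C8–OH and the C2 silyl ether to the free carbinol. The forward steps must tell the primary allylic hydroxyl from the hindered secondary one without closing a dihydrofuran.

16 to 15, and 15 to 13 and 14. The O–O bond is restored, then C2–O and C8–O are cut together. This removes both oxygens, the C2 stereocentre and the Z alkene in one move and leaves a diene with one stereocentre. The forward cycloaddition must choose the face of C2 anti to CH2OTBS and must beat the ene reaction. Likewise 25 goes back through 24 to 23 and 14.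

13 to 11 and 12. The C3–C7 bond is cut (enol triflate plus vinylstannane). The demand is an enol triflate with its double bond between C2 and C3. Likewise 23 goes back to 22 and 12.

11 to 7 and 8, through 9 and 10. The C1–CH3 bond is cut. Conjugate addition creates the quaternary centre from an achiral enone and leaves the enolate double bond exactly where the triflate needs it. The demand is enantiofacial control by the catalyst and efficient O-triflation of a hindered enolate. 22 comes from the same 7 with the mirror-image ligand, through 20 and 21.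

7 to 6, and 6 to 1 and 2, through 3, 4 and 5. The O–Si bond is cut, then the bond between the ring and the CH2O carbon (3, made from 2, adds to 1 as a hydroxymethyl anion equivalent). Two commercial compounds result; the C–Si bond must be oxidised before acid is admitted.

## Other disconnections considered

Alternative 1: The cut removes the ring bond C2–C3 together with C7–C8 and C8–O, opening ring A to the acyclic yne-aldehyde A1 with C8 supplied by carbon monoxide. Forward, Ru3(CO)12 under CO pressure would join the aldehyde, the silyl-capped alkyne and CO in a hetero-Pauson–Khand cyclocarbonylation to the bicyclic butenolide A2.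
- In its favour: one step closes the carbocycle and the lactone and forms two skeletal C–C bonds, where the chosen key step forms none; on bond construction the alternative is the better plan.
- The five-membered lactone fixes the cis relation of C2–O and C8 as rigidly as the peroxide ring does; here the two are equal.
- C1 already carries a carboxyl-level group and C8 (acyl) differs from C2–O without a selective protection; on both points the alternative is better.
- Against it: C2 forms beside a quaternary carbon whose substituents, methyl and CO2Me, differ little in size, so the facial bias should be weaker than for methyl versus CH2OTBS.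
- Forcing conditions (high temperature, pressurised CO) meet an α-formyl ester that can deformylate, and the quaternary centre of A1 needs its own asymmetric synthesis in both enantiomeric series.
- The C7 silyl group must be removed, the lactone reduced, and the ester still turned into the prenyl ketone through an aldehyde.
- Comparison: the mechanism depends on a metallacycle that is sensitive to tether substitution, whereas the chosen cycloaddition needs only light, a dye and oxygen. Step counts should be close, because the gain in bond construction is spent on precursor synthesis and redox corrections.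

Alternative 2: The cut is the ring bond C1–C6. The cyclohexene acid A4 goes back to the 6-vinyl δ-lactone A3, whose silyl ketene acetal undergoes an Ireland–Claisen rearrangement with ring contraction.
- In its favour: a C–C bond and the quaternary centre form in one pericyclic step with chirality transfer through a cyclic boat-like transition state. The C1/C2 relationship is dictated by the lactone stereocentres and not by a modest steric bias; on stereochemical reliability at C1 and C2 the alternative is the better plan.
- C1 receives CO2H directly, a better oxidation level than CH2OTBS.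
- Against it: the Z-alkylidene is not addressed. C3 arrives as an sp3 silyloxy carbon, and C3=C7 would have to be made by olefination of a hindered α-alkoxy ketone with nothing to enforce Z; the chosen plan is clearly better there.
- A surplus C4=C5 alkene must be hydrogenated, benzyl removal clashes with the later alkenes, and ring B would need a different lactone.
- Comparison: A3, with three stereocentres of which two are re-functionalised, needs a long chiral-pool sequence, so step economy should be worse than in the chosen plan.

Alternative 3: The cut is the ring bond C1–C2. The tetrahydrobenzofuran ester A6 opens to the silyl ketene acetal A5 with a 3-furylpropyl chain; anodic oxidation gives a radical cation that is captured by the furan 2-position.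
- In its favour: a skeletal C–C bond, the ring and the quaternary carbon come from an achiral chain in one step; on bond construction the alternative is better than the chosen key step.
- The furan stores C2–O, the cis C3=C7 geometry and C8–O in one ring, so the Z geometry is as secure as with the peroxide; here the two are equal.
- The target needs both configurations of C1, so a resolved racemate of A6 would not be half wasted; the lack of asymmetric induction is a smaller handicap than usual.
- Against it: the absolute configuration is not controlled and a resolution is required.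
- Oxidative unmasking gives a Z-ene-1,4-dicarbonyl with C2 as a ketone, so C2 must be set by reduction in both rings; ring A would need hydride syn to the larger C1 substituent. The chosen route obtains the C2 centre of ring A directly and needs the redox detour only for ring B.
- The Z-oxo-enal isomerises easily and its two carbonyls must be differentiated.
- Comparison: the step count should be comparable, with more redox adjustments and an electrolysis.

Key step: step 5

Assumption 1: which antipode of the phosphoramidite sends methyl to which face of 7 must be assigned in the first run; the ligand (S,R,R)-PA is taken to lead to 11 and its antipode (R,S,S)-PA to 22, and the two ligands exchange steps if the sense is the reverse.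

Assumption 2: stereocentres that are destroyed later (the sulfonyl-bearing carbon of 32, the side-chain carbinol carbons of 37 and 39, C2′ of 24 to 26) are carried as mixtures; 24 to 26 are drawn as the expected major isomer.

(S,R,R)-PA = (S)-1,1′-binaphthyl-2,2′-diyl N,N-bis[(R)-1-phenylethyl]phosphoramidite; (R,S,S)-PA is its mirror image.

## Steps

Step 1
Reactants: 1 3-ethoxycyclohex-2-en-1-one; 2 (chloromethyl)(isopropoxy)dimethylsilane
Product: 6 3-(hydroxymethyl)cyclohex-2-en-1-one, via silylmethyl Grignard reagent 3 (not isolated), via chloromagnesium alkoxide adduct 4 (not isolated), via diol enol ether 5 (not isolated)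
Conditions: 2, Mg, THF, reflux; then 1, 0 °C to rt; then KF, KHCO3, 30% H2O2, MeOH/THF, rt; then 1 M HCl, 0 °C
Reagents that add atoms: hydrogen peroxide, OO; water, O
Why: The silylmethyl Grignard reagent is a hydroxymethyl anion equivalent that adds 1,2 to the vinylogous ester; Tamao oxidation of the C–Si bond under buffered fluoride conditions (which avoid Peterson elimination of the β-hydroxysilane) and then acid give the transposed enone by the Stork–Danheiser sequence. No stereocentre survives.

Step 2
Reactants: 6 3-(hydroxymethyl)cyclohex-2-en-1-one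
Product: 7 3-(TBSOCH2)cyclohex-2-en-1-one
Conditions: TBSCl, imidazole, DMF, 0 °C to rt
Reagents that add atoms: tert-butyldimethylsilyl chloride, CC(C)(C)[Si](C)(C)Cl
Why: Standard silylation of a primary allylic alcohol. TBS is kept as the group whose bulk later steers both the cycloaddition and the ring B hydride reduction, and because a primary neopentyl TBS ether can later be cleaved beside hindered secondary ones.

Step 3
Reactants: 7 3-(TBSOCH2)cyclohex-2-en-1-one; 8 trimethylaluminium
Product: 11 (R)-3-(TBSOCH2)-3-methylcyclohex-1-en-1-yl trifluoromethanesulfonate, via dimethylaluminium enolate 9 (not isolated), via lithium aluminate enolate 10 (not isolated)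
Conditions: Cu(OTf)2 (5 mol %), (S,R,R)-PA (10 mol %), Me3Al, Et2O, −30 °C; then MeLi, THF, −30 to 0 °C; then PhNTf2, 0 °C to rt
Reagents that add atoms: N-phenylbis(trifluoromethanesulfonimide), O=S(=O)(N(c1ccccc1)S(=O)(=O)C(F)(F)F)C(F)(F)F
Why: Asymmetric conjugate addition of Me3Al to a 3-substituted cyclohexenone, catalysed by the chiral complex formed from Cu(OTf)2 and the phosphoramidite, creates the quaternary C1, and the ligand fixes the face of methyl delivery. The enolate double bond is left between C2 and C3, the hindered position that deprotonation of the ketone would not give; MeLi turns the aluminium enolate into the more nucleophilic aluminate, which PhNTf2 triflates on oxygen.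

Step 4
Reactants: 11 (R)-3-(TBSOCH2)-3-methylcyclohex-1-en-1-yl trifluoromethanesulfonate; 12 tributyl(vinyl)stannane
Product: 13 (R)-tert-butyldimethyl[(1-methyl-3-vinylcyclohex-2-en-1-yl)methoxy]silane
Conditions: Pd(PPh3)4 (5 mol %), LiCl, THF, 65 °C
Reagents that add atoms: none
Why: Stille coupling of an enol triflate with a vinylstannane (oxidative addition, chloride-assisted transmetallation, reductive elimination) forms C3–C7 and gives the 1-vinylcyclohexene; the quaternary centre is not involved.

Step 5
Reactants: 13 (R)-tert-butyldimethyl[(1-methyl-3-vinylcyclohex-2-en-1-yl)methoxy]silane; 14 dioxygen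
Product: 15 (8S,8aR)-8-(TBSOCH2)-8-methyl-3,5,6,7,8,8a-hexahydrobenzo[c][1,2]dioxine (ring A endoperoxide; peroxide oxygen on C2 cis to the C1 methyl)
Conditions: O2 (1 atm), 5,10,15,20-tetraphenylporphyrin (0.5 mol %), CH2Cl2, −78 °C, visible light
Reagents that add atoms: none
Why: Energy transfer from the excited porphyrin gives singlet oxygen, which adds suprafacially to the s-cis conformer of the diene C2=C3–C7=C8 in a concerted, asynchronous [4+2] cycloaddition that forms C2–O and C8–O and moves the π bond to C3=C7. The closest known reaction type is the photooxygenation of 1-vinylcycloalkenes to bicyclic 3,6-dihydro-1,2-dioxines. The one new ring, the six-membered 1,2-dioxine, is closed by this cycloaddition mode (both ring bonds in one suprafacial event, not a stepwise exo or endo closure), and because C2, C3, C7 and C8 lie in that ring the new C3=C7 bond can only have C8 cis to C2, that is Z. The single new stereocentre C2 is controlled by the adjacent quaternary C1: in the less congested half-chair transition state the larger CH2OTBS group stands perpendicular to the diene plane and oxygen bonds to C2 from the opposite face, past the smaller methyl group, so the C2 oxygen ends up cis to methyl as ring A requires. The step needs facial selectivity, cycloaddition in preference to the ene reaction, and chemoselectivity: the first rests on the size difference between CH2OTBS and CH3; the second on the absence of hydrogen at C1, so that only the C4 hydrogens are ene-active, and on the unhindered vinyl group, which lets the diene reach the s-cis geometry (low temperature and a non-polar solvent help further); the third on the absence of any other alkene, the ene-reactive prenyl groups being introduced only later. The peroxide is isolated so that a minor C2 epimer and any ene hydroperoxide can be removed before reduction.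

Step 6
Reactants: 15 ring A endoperoxide
Product: 16 (1R,2Z,6S)-6-(TBSOCH2)-2-(2-hydroxyethylidene)-6-methylcyclohexan-1-ol (C2 hydroxyl cis to methyl)
Conditions: thiourea, MeOH, rt
Reagents that add atoms: none
Why: Thiourea cleaves the O–O bond reductively without touching the alkene or the silyl ether, so the ring-enforced Z geometry and the C2 configuration pass unchanged into the enediol.

Step 7
Reactants: 16 ring A enediol
Product: 18 (1R,2Z,6S)-6-(TBSOCH2)-2-(2-chloroethylidene)-6-methylcyclohexan-1-ol, via primary allylic mesylate 17 (not isolated)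
Conditions: MsCl, 2,4,6-collidine, LiCl, DMF, 0 °C
Reagents that add atoms: lithium chloride, [Li+].[Cl-]
Why: The unhindered primary allylic hydroxyl is mesylated much faster than the neopentyl-type secondary one, and chloride in DMF displaces the allylic mesylate by SN2 without transposition because C3 is fully substituted. The neutral Z-chloro alcohol should be stable in the absence of strong base, which alone would close the dihydrofuran.

Step 8
Reactants: 18 ring A chloro alcohol
Product: 19 tert-butyl{[(1R,2Z,6S)-6-(TBSOCH2)-2-(2-chloroethylidene)-6-methylcyclohexyl]oxy}dimethylsilane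
Conditions: TBSOTf, 2,6-lutidine, CH2Cl2, −78 to −20 °C
Reagents that add atoms: tert-butyldimethylsilyl trifluoromethanesulfonate, CC(C)(C)[Si](C)(C)OS(=O)(=O)C(F)(F)F
Why: A silyl triflate with a hindered pyridine base silylates the congested C2 hydroxyl at low temperature in a medium too weakly basic to cause intramolecular displacement of chloride. The ether then blocks dihydrofuran formation and marks C2–O apart from the later side-chain carbinols.

Step 9
Reactants: 7 3-(TBSOCH2)cyclohex-2-en-1-one; 8 trimethylaluminium
Product: 22 (S)-3-(TBSOCH2)-3-methylcyclohex-1-en-1-yl trifluoromethanesulfonate, via dimethylaluminium enolate 20 (not isolated), via lithium aluminate enolate 21 (not isolated)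
Conditions: Cu(OTf)2 (5 mol %), (R,S,S)-PA (10 mol %), Me3Al, Et2O, −30 °C; then MeLi, THF, −30 to 0 °C; then PhNTf2, 0 °C to rt
Reagents that add atoms: N-phenylbis(trifluoromethanesulfonimide), O=S(=O)(N(c1ccccc1)S(=O)(=O)C(F)(F)F)C(F)(F)F
Why: Same asymmetric conjugate addition and enolate triflation as in step 3; the mirror-image ligand delivers methyl to the other face and sets the ring B configuration of C1′.

Step 10
Reactants: 22 (S)-enol triflate; 12 tributyl(vinyl)stannane
Product: 23 (S)-tert-butyldimethyl[(1-methyl-3-vinylcyclohex-2-en-1-yl)methoxy]silane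
Conditions: Pd(PPh3)4 (5 mol %), LiCl, THF, 65 °C
Reagents that add atoms: none
Why: Stille coupling as in step 4, on the enantiomer.

Step 11
Reactants: 23 (S)-diene; 14 dioxygen
Product: 25 (1S,2Z,6R)-6-(TBSOCH2)-2-(2-hydroxyethylidene)-6-methylcyclohexan-1-ol, via enantiomeric endoperoxide 24 (not isolated)
Conditions: O2 (1 atm), 5,10,15,20-tetraphenylporphyrin (0.5 mol %), CH2Cl2, −78 °C, visible light; then thiourea, MeOH, −78 °C to rt
Reagents that add atoms: none
Why: The same [4+2] cycloaddition of singlet oxygen as in step 5 and the same thiourea reduction as in step 6, run in one flask. The C2′ configuration is erased in step 13, so neither epimer separation nor isolation of a peroxide is needed in this series.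

Step 12
Reactants: 25 ring B series enediol
Product: 26 (1S,2Z,6R)-6-(TBSOCH2)-6-methyl-2-[2-(phenylsulfanyl)ethylidene]cyclohexan-1-ol
Conditions: PhSSPh, n-Bu3P, THF, 0 °C to rt
Reagents that add atoms: diphenyl disulfide, c1ccc(SSc2ccccc2)cc1
Why: Hata thioetherification: the alkoxyphosphonium ion forms only at the unhindered primary allylic oxygen and is displaced by thiophenolate in an SN2 reaction. One step therefore distinguishes C8′ from C2′ and installs the future sulfone sulfur at the sulfide level, which does not acidify C8′ during the enone stage.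

Step 13
Reactants: 26 hydroxy sulfide
Product: 27 (2Z,6R)-6-(TBSOCH2)-6-methyl-2-[2-(phenylsulfanyl)ethylidene]cyclohexan-1-one
Conditions: Dess–Martin periodinane, NaHCO3, CH2Cl2, 0 °C
Reagents that add atoms: none
Why: Dess–Martin oxidation of the secondary allylic alcohol; the periodinane oxidises alcohols far faster than thioethers, and the buffered, non-nucleophilic medium should keep the Z-enone from isomerising. Both C2′ epimers converge here.

Step 14
Reactants: 27 Z-enone
Product: 28 (1R,2Z,6R)-6-(TBSOCH2)-6-methyl-2-[2-(phenylsulfanyl)ethylidene]cyclohexan-1-ol (C2′ hydroxyl trans to methyl)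
Conditions: NaBH4, CeCl3·7H2O, MeOH, −78 °C
Reagents that add atoms: none
Why: Luche 1,2-reduction of the enone. By the Felkin–Anh mode, hydride should add anti to the CH2OTBS group on C1′, which is larger and more electron-withdrawing than methyl and cannot chelate; the new hydroxyl then lies cis to CH2OTBS and trans to methyl, the ring B relationship.

Step 15
Reactants: 28 ring B hydroxy sulfide
Product: 29 tert-butyl{[(1R,2Z,6R)-6-(TBSOCH2)-6-methyl-2-[2-(phenylsulfanyl)ethylidene]cyclohexyl]oxy}dimethylsilane
Conditions: TBSOTf, 2,6-lutidine, CH2Cl2, −78 to 0 °C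
Reagents that add atoms: tert-butyldimethylsilyl trifluoromethanesulfonate, CC(C)(C)[Si](C)(C)OS(=O)(=O)C(F)(F)F
Why: Silylation of the hindered secondary hydroxyl as in step 8, so that no alkoxide is present when the sulfone is deprotonated.

Step 16
Reactants: 29 ring B silyl ether sulfide
Product: 30 tert-butyl{[(1R,2Z,6R)-6-(TBSOCH2)-6-methyl-2-[2-(phenylsulfonyl)ethylidene]cyclohexyl]oxy}dimethylsilane
Conditions: (NH4)6Mo7O24·4H2O (10 mol %), 30% H2O2 (2.5 equiv), EtOH, 0 °C to rt
Reagents that add atoms: hydrogen peroxide, OO
Why: (NH4)6Mo7O24-catalysed peroxide oxidation takes the sulfide through the sulfoxide to the sulfone faster than it epoxidises the hindered trisubstituted alkene; silyl ethers are stable to it. Rapid onward oxidation at 0 °C should leave the allylic sulfoxide too little time to equilibrate with its sulfenate, which is the one pathway that could erode the Z geometry.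

Step 17
Reactants: 30 ring B sulfone; 19 ring A allylic chloride
Product: 32 (1Z,4Z)-1-[(2R,3R)-2-(TBSO)-3-(TBSOCH2)-3-methylcyclohexylidene]-2-(phenylsulfonyl)-4-[(2R,3S)-2-(TBSO)-3-(TBSOCH2)-3-methylcyclohexylidene]butane (epimers at the sulfonyl carbon), via lithiated sulfone 31 (not isolated)
Conditions: 30, n-BuLi, THF, −78 °C; then 19, DMPU, −78 to −30 °C
Reagents that add atoms: none
Why: Alkylation of an allylic α-sulfonyl carbanion at its α-carbon by a primary allylic chloride in an SN2 reaction forms C8–C8′; SN2′ attack is blocked because C3 is fully substituted, and both Z alkenes are spectators at low temperature. Any minor enantiomer of either half ends mainly in separable diastereomers, so the enantiomeric purity of 32 should exceed that of the halves.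

Step 18
Reactants: 32 coupled sulfone
Product: 33 (1Z,4Z)-1-[(2R,3S)-2-(TBSO)-3-(TBSOCH2)-3-methylcyclohexylidene]-4-[(2R,3R)-2-(TBSO)-3-(TBSOCH2)-3-methylcyclohexylidene]butane
Conditions: PdCl2(dppp) (10 mol %), LiBHEt3, THF, 0 °C
Reagents that add atoms: none
Why: PdCl2(dppp)-catalysed hydride desulfonylation of an allylic sulfone: ionisation gives an allylpalladium species over C8′–C7′–C3′ and hydride goes to the less substituted end C8′, restoring the C7′=C3′ alkene. Exchange of the substituents on C3′ would need palladium σ-bonded to a fully substituted carbon, so the Z geometry should be kept.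

Step 19
Reactants: 33 tetrasilyl ether
Product: 34 (1Z,4Z)-1-[(2R,3S)-2-(TBSO)-3-(hydroxymethyl)-3-methylcyclohexylidene]-4-[(2R,3R)-2-(TBSO)-3-(hydroxymethyl)-3-methylcyclohexylidene]butane
Conditions: HF·pyridine, pyridine, THF, 0 °C
Reagents that add atoms: none
Why: Buffered HF·pyridine cleaves the two primary neopentyl silyl ethers much faster than the two secondary ones, which are flanked by a quaternary carbon and an sp2 carbon.

Step 20
Reactants: 34 diol
Product: 35 (1Z,4Z)-1-[(2R,3R)-2-(TBSO)-3-formyl-3-methylcyclohexylidene]-4-[(2R,3S)-2-(TBSO)-3-formyl-3-methylcyclohexylidene]butane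
Conditions: Dess–Martin periodinane, NaHCO3, CH2Cl2, rt
Reagents that add atoms: none
Why: Dess–Martin oxidation of both primary alcohols; the α-carbons are quaternary, so neither epimerisation nor β-elimination of the silyloxy group can occur.

Step 21
Reactants: 35 dialdehyde; 36 allylmagnesium bromide
Product: 37 (1Z,4Z)-1-[(2R,3S)-2-(TBSO)-3-(1-hydroxybut-3-en-1-yl)-3-methylcyclohexylidene]-4-[(2R,3R)-2-(TBSO)-3-(1-hydroxybut-3-en-1-yl)-3-methylcyclohexylidene]butane (side-chain carbinol epimers)
Conditions: allylmagnesium bromide (3 equiv), Et2O, −78 °C; then aq NH4Cl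
Reagents that add atoms: allylmagnesium bromide (second equivalent), C=CC[Mg]Br
Why: Two-fold Grignard addition: each of the two non-enolisable formyl groups takes up one allyl group, so two equivalents of 36 are consumed and a slight excess is used. Allyl is chosen because a prenyl metal would bond through its γ-carbon; the two new carbinol centres form unselectively and are removed in step 23.

Step 22
Reactants: 37 bis(allyl carbinol); 38 2-methylbut-2-ene
Product: 39 (1Z,4Z)-1-[(2R,3S)-2-(TBSO)-3-(1-hydroxy-4-methylpent-3-en-1-yl)-3-methylcyclohexylidene]-4-[(2R,3R)-2-(TBSO)-3-(1-hydroxy-4-methylpent-3-en-1-yl)-3-methylcyclohexylidene]butane (side-chain carbinol epimers)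
Conditions: (H2IMes)(PCy3)Cl2Ru=CHPh (second-generation Grubbs catalyst, 10 mol %), 2-methylbut-2-ene/CH2Cl2, 40 °C, sealed tube
Reagents that add atoms: 2-methylbut-2-ene (second equivalent), CC=C(C)C
Why: Two-fold olefin cross-metathesis: each monosubstituted alkene exchanges =CH2 for =CMe2 with one molecule of 38 and loses propene, 38 being present in large excess as co-solvent. The trisubstituted exocyclic alkenes are too hindered to enter the catalytic cycle.

Step 23
Reactants: 39 bis(prenyl carbinol)
Product: 40 (1Z,4Z)-1-[(2R,3R)-2-(TBSO)-3-methyl-3-(4-methylpent-3-enoyl)cyclohexylidene]-4-[(2R,3S)-2-(TBSO)-3-methyl-3-(4-methylpent-3-enoyl)cyclohexylidene]butane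
Conditions: Dess–Martin periodinane, NaHCO3, CH2Cl2, 0 °C to rt
Reagents that add atoms: none
Why: Buffered Dess–Martin oxidation gives the β,γ-unsaturated ketones without the acid or base that would move the alkene into conjugation; the silyl ethers keep the ring carbinols out of the oxidation.

Step 24
Reactants: 40 bis(silyl ether) diketone
Product: 41 CNP0297042.3, (1Z,4Z)-1-[(2R,3R)-2-hydroxy-3-methyl-3-(4-methylpent-3-enoyl)cyclohexylidene]-4-[(2R,3S)-2-hydroxy-3-methyl-3-(4-methylpent-3-enoyl)cyclohexylidene]butane
Conditions: HF·pyridine, pyridine, THF, 0 °C to rt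
Reagents that add atoms: none
Why: Pyridine-buffered HF·pyridine removes the secondary silyl ethers under weakly acidic, non-basic conditions that should neither conjugate the β,γ-enones nor trigger retro-aldol cleavage; no stereocentre is touched.

## Compound list

1 | 3-ethoxycyclohex-2-en-1-one | CCOC1=CC(=O)CCC1 | starting material
2 | (chloromethyl)(isopropoxy)dimethylsilane | CC(C)O[Si](C)(C)CCl | starting material
3 | [(isopropoxydimethylsilyl)methyl]magnesium chloride (not isolated) | CC(C)O[Si](C)(C)C[Mg]Cl | intermediate
4 | chloromagnesium 3-ethoxy-1-[(isopropoxydimethylsilyl)methyl]cyclohex-2-en-1-olate, racemic (not isolated) | CCOC1=CC(CCC1)(C[Si](C)(C)OC(C)C)O[Mg]Cl | intermediate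
5 | 3-ethoxy-1-(hydroxymethyl)cyclohex-2-en-1-ol, racemic (not isolated) | CCOC1=CC(O)(CO)CCC1 | intermediate
6 | 3-(hydroxymethyl)cyclohex-2-en-1-one | O=C1C=C(CO)CCC1 | intermediate
7 | 3-(TBSOCH2)cyclohex-2-en-1-one | CC(C)(C)[Si](C)(C)OCC1=CC(=O)CCC1 | intermediate
8 | trimethylaluminium | C[Al](C)C | starting material
9 | dimethylaluminium (R)-3-(TBSOCH2)-3-methylcyclohex-1-en-1-olate (not isolated) | CC(C)(C)[Si](C)(C)OC[C@]1(C)CCCC(O[Al](C)C)=C1 | intermediate
10 | lithium trimethyl[(R)-3-(TBSOCH2)-3-methylcyclohex-1-en-1-olato]aluminate (not isolated) | [Li+].CC(C)(C)[Si](C)(C)OC[C@]1(C)CCCC(O[Al-](C)(C)C)=C1 | intermediate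
11 | (R)-3-(TBSOCH2)-3-methylcyclohex-1-en-1-yl trifluoromethanesulfonate | CC(C)(C)[Si](C)(C)OC[C@]1(C)CCCC(OS(=O)(=O)C(F)(F)F)=C1 | intermediate
12 | tributyl(vinyl)stannane | CCCC[Sn](CCCC)(CCCC)C=C | starting material
13 | (R)-tert-butyldimethyl[(1-methyl-3-vinylcyclohex-2-en-1-yl)methoxy]silane | CC(C)(C)[Si](C)(C)OC[C@]1(C)CCCC(C=C)=C1 | intermediate
14 | dioxygen | O=O | starting material
15 | (8S,8aR)-8-(TBSOCH2)-8-methyl-3,5,6,7,8,8a-hexahydrobenzo[c][1,2]dioxine | CC(C)(C)[Si](C)(C)OC[C@]1(C)CCCC2=CCOO[C@@H]12 | intermediate
16 | (1R,2Z,6S)-6-(TBSOCH2)-2-(2-hydroxyethylidene)-6-methylcyclohexan-1-ol | CC(C)(C)[Si](C)(C)OC[C@]1(C)CCC/C(=C/CO)[C@H]1O | intermediate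
17 | 2-[(1Z,2R,3S)-3-(TBSOCH2)-2-hydroxy-3-methylcyclohexylidene]ethyl methanesulfonate (not isolated) | CC(C)(C)[Si](C)(C)OC[C@]1(C)CCC/C(=C/COS(C)(=O)=O)[C@H]1O | intermediate
18 | (1R,2Z,6S)-6-(TBSOCH2)-2-(2-chloroethylidene)-6-methylcyclohexan-1-ol | CC(C)(C)[Si](C)(C)OC[C@]1(C)CCC/C(=C/CCl)[C@H]1O | intermediate
19 | tert-butyl{[(1R,2Z,6S)-6-(TBSOCH2)-2-(2-chloroethylidene)-6-methylcyclohexyl]oxy}dimethylsilane | CC(C)(C)[Si](C)(C)OC[C@]1(C)CCC/C(=C/CCl)[C@H]1O[Si](C)(C)C(C)(C)C | intermediate
20 | dimethylaluminium (S)-3-(TBSOCH2)-3-methylcyclohex-1-en-1-olate (not isolated) | CC(C)(C)[Si](C)(C)OC[C@@]1(C)CCCC(O[Al](C)C)=C1 | intermediate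
21 | lithium trimethyl[(S)-3-(TBSOCH2)-3-methylcyclohex-1-en-1-olato]aluminate (not isolated) | [Li+].CC(C)(C)[Si](C)(C)OC[C@@]1(C)CCCC(O[Al-](C)(C)C)=C1 | intermediate
22 | (S)-3-(TBSOCH2)-3-methylcyclohex-1-en-1-yl trifluoromethanesulfonate | CC(C)(C)[Si](C)(C)OC[C@@]1(C)CCCC(OS(=O)(=O)C(F)(F)F)=C1 | intermediate
23 | (S)-tert-butyldimethyl[(1-methyl-3-vinylcyclohex-2-en-1-yl)methoxy]silane | CC(C)(C)[Si](C)(C)OC[C@@]1(C)CCCC(C=C)=C1 | intermediate
24 | (8R,8aS)-8-(TBSOCH2)-8-methyl-3,5,6,7,8,8a-hexahydrobenzo[c][1,2]dioxine, expected major epimer (not isolated) | CC(C)(C)[Si](C)(C)OC[C@@]1(C)CCCC2=CCOO[C@H]12 | intermediate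
25 | (1S,2Z,6R)-6-(TBSOCH2)-2-(2-hydroxyethylidene)-6-methylcyclohexan-1-ol | CC(C)(C)[Si](C)(C)OC[C@@]1(C)CCC/C(=C/CO)[C@@H]1O | intermediate
26 | (1S,2Z,6R)-6-(TBSOCH2)-6-methyl-2-[2-(phenylsulfanyl)ethylidene]cyclohexan-1-ol | CC(C)(C)[Si](C)(C)OC[C@@]1(C)CCC/C(=C/CSc2ccccc2)[C@@H]1O | intermediate
27 | (2Z,6R)-6-(TBSOCH2)-6-methyl-2-[2-(phenylsulfanyl)ethylidene]cyclohexan-1-one | CC(C)(C)[Si](C)(C)OC[C@@]1(C)CCC/C(=C/CSc2ccccc2)C1=O | intermediate
28 | (1R,2Z,6R)-6-(TBSOCH2)-6-methyl-2-[2-(phenylsulfanyl)ethylidene]cyclohexan-1-ol | CC(C)(C)[Si](C)(C)OC[C@@]1(C)CCC/C(=C/CSc2ccccc2)[C@H]1O | intermediate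
29 | tert-butyl{[(1R,2Z,6R)-6-(TBSOCH2)-6-methyl-2-[2-(phenylsulfanyl)ethylidene]cyclohexyl]oxy}dimethylsilane | CC(C)(C)[Si](C)(C)OC[C@@]1(C)CCC/C(=C/CSc2ccccc2)[C@H]1O[Si](C)(C)C(C)(C)C | intermediate
30 | tert-butyl{[(1R,2Z,6R)-6-(TBSOCH2)-6-methyl-2-[2-(phenylsulfonyl)ethylidene]cyclohexyl]oxy}dimethylsilane | CC(C)(C)[Si](C)(C)OC[C@@]1(C)CCC/C(=C/CS(=O)(=O)c2ccccc2)[C@H]1O[Si](C)(C)C(C)(C)C | intermediate
31 | lithium salt of the α-sulfonyl carbanion of 30 (not isolated) | [Li+].CC(C)(C)[Si](C)(C)OC[C@@]1(C)CCC/C(=C/[CH-]S(=O)(=O)c2ccccc2)[C@H]1O[Si](C)(C)C(C)(C)C | intermediate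
32 | (1Z,4Z)-1-[(2R,3R)-2-(TBSO)-3-(TBSOCH2)-3-methylcyclohexylidene]-2-(phenylsulfonyl)-4-[(2R,3S)-2-(TBSO)-3-(TBSOCH2)-3-methylcyclohexylidene]butane, epimers at the sulfonyl carbon | CC(C)(C)[Si](C)(C)OC[C@]1(C)CCC/C(=C/CC(/C=C2/CCC[C@](C)(CO[Si](C)(C)C(C)(C)C)[C@@H]2O[Si](C)(C)C(C)(C)C)S(=O)(=O)c2ccccc2)[C@H]1O[Si](C)(C)C(C)(C)C | intermediate
33 | (1Z,4Z)-1-[(2R,3S)-2-(TBSO)-3-(TBSOCH2)-3-methylcyclohexylidene]-4-[(2R,3R)-2-(TBSO)-3-(TBSOCH2)-3-methylcyclohexylidene]butane | CC(C)(C)[Si](C)(C)OC[C@]1(C)CCC/C(=C/CC/C=C2/CCC[C@](C)(CO[Si](C)(C)C(C)(C)C)[C@@H]2O[Si](C)(C)C(C)(C)C)[C@H]1O[Si](C)(C)C(C)(C)C | intermediate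
34 | (1Z,4Z)-1-[(2R,3S)-2-(TBSO)-3-(hydroxymethyl)-3-methylcyclohexylidene]-4-[(2R,3R)-2-(TBSO)-3-(hydroxymethyl)-3-methylcyclohexylidene]butane | OC[C@]1(C)CCC/C(=C/CC/C=C2/CCC[C@](C)(CO)[C@@H]2O[Si](C)(C)C(C)(C)C)[C@H]1O[Si](C)(C)C(C)(C)C | intermediate
35 | (1Z,4Z)-1-[(2R,3R)-2-(TBSO)-3-formyl-3-methylcyclohexylidene]-4-[(2R,3S)-2-(TBSO)-3-formyl-3-methylcyclohexylidene]butane | O=C[C@]1(C)CCC/C(=C/CC/C=C2/CCC[C@](C)(C=O)[C@@H]2O[Si](C)(C)C(C)(C)C)[C@H]1O[Si](C)(C)C(C)(C)C | intermediate
36 | allylmagnesium bromide | C=CC[Mg]Br | starting material
37 | (1Z,4Z)-1-[(2R,3S)-2-(TBSO)-3-(1-hydroxybut-3-en-1-yl)-3-methylcyclohexylidene]-4-[(2R,3R)-2-(TBSO)-3-(1-hydroxybut-3-en-1-yl)-3-methylcyclohexylidene]butane, side-chain carbinol epimers | C=CCC(O)[C@]1(C)CCC/C(=C/CC/C=C2/CCC[C@](C)(C(O)CC=C)[C@@H]2O[Si](C)(C)C(C)(C)C)[C@H]1O[Si](C)(C)C(C)(C)C | intermediate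
38 | 2-methylbut-2-ene | CC=C(C)C | starting material
39 | (1Z,4Z)-1-[(2R,3S)-2-(TBSO)-3-(1-hydroxy-4-methylpent-3-en-1-yl)-3-methylcyclohexylidene]-4-[(2R,3R)-2-(TBSO)-3-(1-hydroxy-4-methylpent-3-en-1-yl)-3-methylcyclohexylidene]butane, side-chain carbinol epimers | CC(C)=CCC(O)[C@]1(C)CCC/C(=C/CC/C=C2/CCC[C@](C)(C(O)CC=C(C)C)[C@@H]2O[Si](C)(C)C(C)(C)C)[C@H]1O[Si](C)(C)C(C)(C)C | intermediate
40 | (1Z,4Z)-1-[(2R,3R)-2-(TBSO)-3-methyl-3-(4-methylpent-3-enoyl)cyclohexylidene]-4-[(2R,3S)-2-(TBSO)-3-methyl-3-(4-methylpent-3-enoyl)cyclohexylidene]butane | CC(C)=CCC(=O)[C@]1(C)CCC/C(=C/CC/C=C2/CCC[C@](C)(C(=O)CC=C(C)C)[C@@H]2O[Si](C)(C)C(C)(C)C)[C@H]1O[Si](C)(C)C(C)(C)C | intermediate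
41 | CNP0297042.3, (1Z,4Z)-1-[(2R,3R)-2-hydroxy-3-methyl-3-(4-methylpent-3-enoyl)cyclohexylidene]-4-[(2R,3S)-2-hydroxy-3-methyl-3-(4-methylpent-3-enoyl)cyclohexylidene]butane | CC(C)=CCC(=O)[C@]1(C)CCC/C(=C/CC/C=C2/CCC[C@](C)(C(=O)CC=C(C)C)[C@@H]2O)[C@H]1O | target

## Step count and least certain steps

Total: 24 steps. Longest linear sequence: 18 steps (steps 1, 2, 9 to 16, 17 to 24). The ring A branch (steps 3 to 8) joins at step 17.

Step 5 (key step). The most likely failure is poor facial selectivity at C2, because the two faces differ only by methyl versus CH2OTBS on the neighbouring quaternary carbon; diversion into the ene pathway through the C4 hydrogens is the second risk. The fallback replaces substrate-controlled oxygen delivery by a hydroxyl-directed hydride delivery; it sets out from 16 obtained together with its epimeric diol F1 and comes back at 16. Pivaloyl chloride and pyridine at 0 °C would acylate the primary allylic hydroxyl of the mixture, giving the epimeric pivalate F2 beside its C2 epimer, and Dess–Martin oxidation would converge both on the enone F3. HF·pyridine would then free the neopentyl hydroxyl to give the hydroxy enone F4. Me4NBH(OAc)3 in MeCN/AcOH at −20 °C (Evans–Saksena reduction) binds to the CH2OH group and delivers hydride intramolecularly to the carbonyl face on the CH2OH side, so the C2 hydroxyl of the diol F5 should lie cis to methyl. TBSCl and imidazole would silylate only the primary hydroxyl to give the silyl ether pivalate F6, and i-Bu2AlH at −78 °C would remove the pivalate to give 16.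

Step 14. Hydride delivery may be poorly face-selective, since both faces of the C2′ carbonyl are flanked by the same quaternary carbon and the preference rests on CH2OTBS standing anti to the nucleophile. The fallback replaces substrate control by catalyst control; it sets out from 27 and comes back at 28 and needs no new intermediate (entry F0). It is a Corey–Bakshi–Shibata reduction with BH3·SMe2 and (S)- or (R)-2-methyl-5,5-diphenyl-3,4-propano-1,3,2-oxazaborolidine, the antipode chosen so that the catalyst, which should treat the quaternary carbon as the large group, directs hydride to the required face.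

Step 18. The allylpalladium intermediate could lose the Z geometry or deliver hydride to C3′ (double-bond transposition), because the C2′ silyloxy carbon occupies the crowded anti position of the allyl unit. The fallback avoids both the sulfone and the allylpalladium species; it sets out from 29 and 19 and comes back at 33. The sulfide 29 would be deprotonated α to sulfur (n-BuLi, DABCO, THF, −78 °C) and alkylated with 19 in a Biellmann-type coupling to the coupled thioether F7, whose C–S bond would be cleaved with lithium in ethylamine at −78 °C (electron transfer, then protonation of the allyl anion at the less hindered carbon).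

Step 7. Intramolecular displacement may compete: the C2 hydroxyl sits cis to the activated C8 and can close a 2,5-dihydrofuran, and mesylation may not be fully selective for the primary hydroxyl. The fallback never has a free C2 hydroxyl beside a leaving group at C8; it sets out from 16 and comes back at 19. Ac2O and 2,4,6-collidine at −20 °C would acetylate the primary hydroxyl to the acetate F8, TBSOTf and 2,6-lutidine would silylate C2 to the silylated acetate F9, K2CO3 in MeOH at 0 °C would give the allylic alcohol F10, and MsCl, collidine and LiCl would convert this alcohol into 19.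

Steps 3 and 9 (mirror images of one another). The hindered aluminate enolate may be captured incompletely, with protonation giving a ketone from which the C2=C3 enol triflate cannot be made regioselectively, and the oxygenated 3-substituent may lower the enantioselectivity. The fallback separates conjugate addition from triflation; it sets out from 7 and comes back at 11 (ring A) or 22 (ring B). The aluminium enolate would be quenched with TMSOTf to the isolable trimethylsilyl enol ether F11 (ring B: its enantiomer F12), MeLi in THF at 0 °C would regenerate the regiodefined lithium enolate, and PhNTf2 would give the triflate. A shortfall in enantiomeric purity is partly absorbed at step 17, where minor enantiomers end in separable diastereomers.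

## Further compounds

F1 | step 5 | (1S,2Z,6S)-6-(TBSOCH2)-2-(2-hydroxyethylidene)-6-methylcyclohexan-1-ol, C2 epimer of 16 | CC(C)(C)[Si](C)(C)OC[C@]1(C)CCC/C(=C/CO)[C@@H]1O
F2 | step 5 | 2-[(1Z,2S,3S)-3-(TBSOCH2)-2-hydroxy-3-methylcyclohexylidene]ethyl pivalate | CC(C)(C)[Si](C)(C)OC[C@]1(C)CCC/C(=C/COC(=O)C(C)(C)C)[C@@H]1O
F3 | step 5 | 2-[(1Z,3S)-3-(TBSOCH2)-3-methyl-2-oxocyclohexylidene]ethyl pivalate | CC(C)(C)[Si](C)(C)OC[C@]1(C)CCC/C(=C/COC(=O)C(C)(C)C)C1=O
F4 | step 5 | 2-[(1Z,3S)-3-(hydroxymethyl)-3-methyl-2-oxocyclohexylidene]ethyl pivalate | OC[C@]1(C)CCC/C(=C/COC(=O)C(C)(C)C)C1=O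
F5 | step 5 | 2-[(1Z,2R,3S)-2-hydroxy-3-(hydroxymethyl)-3-methylcyclohexylidene]ethyl pivalate | OC[C@]1(C)CCC/C(=C/COC(=O)C(C)(C)C)[C@H]1O
F6 | step 5 | 2-[(1Z,2R,3S)-3-(TBSOCH2)-2-hydroxy-3-methylcyclohexylidene]ethyl pivalate | CC(C)(C)[Si](C)(C)OC[C@]1(C)CCC/C(=C/COC(=O)C(C)(C)C)[C@H]1O
F0 | step 14 | none | none
F7 | step 18 | (1Z,4Z)-1-[(2R,3R)-2-(TBSO)-3-(TBSOCH2)-3-methylcyclohexylidene]-2-(phenylsulfanyl)-4-[(2R,3S)-2-(TBSO)-3-(TBSOCH2)-3-methylcyclohexylidene]butane, epimers at the sulfur-bearing carbon | CC(C)(C)[Si](C)(C)OC[C@]1(C)CCC/C(=C/CC(/C=C2/CCC[C@](C)(CO[Si](C)(C)C(C)(C)C)[C@@H]2O[Si](C)(C)C(C)(C)C)Sc2ccccc2)[C@H]1O[Si](C)(C)C(C)(C)C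
F8 | step 7 | 2-[(1Z,2R,3S)-3-(TBSOCH2)-2-hydroxy-3-methylcyclohexylidene]ethyl acetate | CC(C)(C)[Si](C)(C)OC[C@]1(C)CCC/C(=C/COC(C)=O)[C@H]1O
F9 | step 7 | 2-[(1Z,2R,3S)-2-(TBSO)-3-(TBSOCH2)-3-methylcyclohexylidene]ethyl acetate | CC(C)(C)[Si](C)(C)OC[C@]1(C)CCC/C(=C/COC(C)=O)[C@H]1O[Si](C)(C)C(C)(C)C
F10 | step 7 | 2-[(1Z,2R,3S)-2-(TBSO)-3-(TBSOCH2)-3-methylcyclohexylidene]ethan-1-ol | CC(C)(C)[Si](C)(C)OC[C@]1(C)CCC/C(=C/CO)[C@H]1O[Si](C)(C)C(C)(C)C
F11 | step 3 | tert-butyldimethyl{[(1R)-1-methyl-3-[(trimethylsilyl)oxy]cyclohex-2-en-1-yl]methoxy}silane | CC(C)(C)[Si](C)(C)OC[C@]1(C)CCCC(O[Si](C)(C)C)=C1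
F12 | step 9 | tert-butyldimethyl{[(1S)-1-methyl-3-[(trimethylsilyl)oxy]cyclohex-2-en-1-yl]methoxy}silane | CC(C)(C)[Si](C)(C)OC[C@@]1(C)CCCC(O[Si](C)(C)C)=C1
A1 | alternative 1 | methyl (R)-2-formyl-2-methyl-7-(trimethylsilyl)hept-6-ynoate | COC(=O)[C@@](C)(C=O)CCCC#C[Si](C)(C)C
A2 | alternative 1 | methyl (7R,7aS)-7-methyl-2-oxo-3-(trimethylsilyl)-2,4,5,6,7,7a-hexahydro-1-benzofuran-7-carboxylate | COC(=O)[C@]1(C)CCCC2=C([Si](C)(C)C)C(=O)O[C@@H]12
A3 | alternative 2 | 4-(benzyloxy)-5-(TBSO)-6-ethenyl-3-methyloxan-2-one, benzyloxy cis to vinyl and silyloxy trans to both, C3 unspecified | C=C[C@@H]1OC(=O)C(C)[C@H](OCc2ccccc2)[C@H]1O[Si](C)(C)C(C)(C)C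
A4 | alternative 2 | 2-(benzyloxy)-3-(TBSO)-1-methylcyclohex-4-ene-1-carboxylic acid, C1 and C2 as in ring A | OC(=O)[C@]1(C)CC=C[C@H](O[Si](C)(C)C(C)(C)C)[C@H]1OCc1ccccc1
A5 | alternative 3 | {[5-(furan-3-yl)-1-methoxy-2-methylpent-1-en-1-yl]oxy}trimethylsilane | COC(O[Si](C)(C)C)=C(C)CCCc1ccoc1
A6 | alternative 3 | methyl 7-methyl-4,5,6,7-tetrahydro-1-benzofuran-7-carboxylate, racemic | COC(=O)C1(C)CCCc2ccoc12
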